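**Retrosynthesis**
- The target is (2S)-6,8,3'-triprenyl-7,4'-dihydroxyflavanone. Disconnect the C2–O bond (intramolecular oxa-Michael) to a 2'-hydroxychalcone. This is the only ring formed in the route, and it sets C2.
- Disconnect the chalcone C=C (Claisen–Schmidt) to 3,5-diprenyl-2,4-dihydroxyacetophenone and 3-prenyl-4-hydroxybenzaldehyde.
- Both prenylated partners come from direct ortho-C-prenylation of commercial phenols with prenyl bromide. Both aromatic rings are therefore present before the single ring-forming step.

Assumption: the 9-amino-9-deoxy-epi-quinine catalyst is taken to give the (2S) enantiomer. If (2R) is obtained, the quinidine-derived pseudoenantiomer is used instead.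

---

**Step 1**
Reactants: 1 (2,4-dihydroxyacetophenone); 2 (prenyl bromide)
Product: 3 (1-[2,4-dihydroxy-3,5-bis(3-methylbut-2-enyl)phenyl]ethan-1-one)
Conditions: 2 (2.3 equiv), KOH (3 equiv), MeOH/H2O, 0 °C → rt, 16 h; chromatographic separation from the mono-prenyl compound (recycled) and from O-prenyl by-products
Reagents that add atoms: prenyl bromide, CC(C)=CCBr
Why: Phenolate ortho-C-alkylation of the two activated positions (C3 between the OH groups, and C5 ortho to the 4-OH) by an SN2-type allylic alkylation gives the 6,8-diprenyl A-ring pattern after cyclisation. The yield is modest (about 30%), but the step is short and uses cheap reagents.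

**Step 2**
Reactants: 4 (4-hydroxybenzaldehyde); 2 (prenyl bromide)
Product: 5 (4-hydroxy-3-(3-methylbut-2-enyl)benzaldehyde)
Conditions: 2 (1.1 equiv), NaOH (2.2 equiv), H2O, 0 °C → rt, 12 h; acidify to pH 3, extract, chromatography
Reagents that add atoms: prenyl bromide, CC(C)=CCBr
Why: In water, the hydrogen-bonded phenolate reacts at carbon (ortho) rather than oxygen, giving the 3'-prenyl B-ring precursor by the same ortho-C-alkylation as Step 1. The para-CHO group blocks the para position.

**Step 3**
Reactants: 3 (diprenyl acetophenone); 5 (prenyl hydroxybenzaldehyde)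
Product: 6 ((E)-1-[2,4-dihydroxy-3,5-bis(3-methylbut-2-enyl)phenyl]-3-[4-hydroxy-3-(3-methylbut-2-enyl)phenyl]prop-2-en-1-one)
Conditions: KOH (5 equiv), EtOH/H2O 4:1, rt → 40 °C, 72 h, N2; quench with cold 1 M HCl to pH 3
Reagents that add atoms: none
Why: Base-mediated Claisen–Schmidt (aldol condensation) gives the E-chalcone, and the three phenols are tolerated as phenolates. The cold acidic quench limits spontaneous racemic cyclisation. No stereocenter is formed.

**Step 4**
Reactants: 6 (chalcone); 7 (9-amino-9-deoxy-epi-quinine, catalyst); 8 (3,5-bis(trifluoromethyl)benzoic acid, co-catalyst)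
Product: 9 ((2S)-6,8,3'-triprenyl-7,4'-dihydroxyflavanone, the target)
Conditions: 7 (20 mol%), 8 (40 mol%), PhMe (0.05 M), 40 °C, 120 h; stop at about 85% conversion and recycle unreacted 6
Reagents that add atoms: none (an isomerisation; the catalyst and acid are not incorporated)
Why: Proposed new method: the primary amine condenses with the aryl ketone of 6 to give a chiral iminium ion. The protonated quinuclidine and the benzoate ion-pair hydrogen-bond the 2'-OH, which then adds 6-endo to the β-carbon on one enantioface (intramolecular oxa-Michael). This sets C2 as (S), and hydrolysis releases the flavanone. The closest known reaction is the cinchona primary-amine/acid-catalysed oxa-Michael cyclisation of simple 2'-hydroxychalcones to flavanones. The new element is applying it to a fully unprotected, triprenylated 2',4,4'-trihydroxychalcone. Its two para-OH groups deactivate the enone and would be deprotonated by basic bifunctional catalysts, which shut down the thiourea-type pathway. The weakly acidic 1:2 amine/acid buffer keeps the phenols neutral and drives the chalcone → flavanone equilibrium forward. The acid is mild enough not to cyclise the prenyl groups onto the ortho OH groups. No later step touches C2, so the configuration is retained.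

---

**Compound list**

| No. | Name | SMILES | Role |
|---|---|---|---|
| 1 | 2,4-dihydroxyacetophenone | CC(=O)c1ccc(O)cc1O | starting material |
| 2 | prenyl bromide | CC(C)=CCBr | starting material |
| 3 | 3,5-diprenyl-2,4-dihydroxyacetophenone | CC(=O)c1cc(CC=C(C)C)c(O)c(CC=C(C)C)c1O | intermediate |
| 4 | 4-hydroxybenzaldehyde | O=Cc1ccc(O)cc1 | starting material |
| 5 | 4-hydroxy-3-prenylbenzaldehyde | O=Cc1ccc(O)c(CC=C(C)C)c1 | intermediate |
| 6 | (E)-2',4,4'-trihydroxy-3,3',5'-triprenylchalcone | CC(C)=CCc1cc(/C=C/C(=O)c2cc(CC=C(C)C)c(O)c(CC=C(C)C)c2O)ccc1O | intermediate |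
| 7 | 9-amino-9-deoxy-epi-quinine (organocatalyst) | C=C[C@H]1CN2CC[C@H]1C[C@H]2[C@@H](N)c1ccnc2ccc(OC)cc12 | starting material |
| 8 | 3,5-bis(trifluoromethyl)benzoic acid (co-catalyst) | OC(=O)c1cc(cc(c1)C(F)(F)F)C(F)(F)F | starting material |
| 9 | (2S)-6,8,3'-triprenyl-7,4'-dihydroxyflavanone | CC(C)=CCc1cc([C@@H]2CC(=O)c3cc(CC=C(C)C)c(O)c(CC=C(C)C)c3O2)ccc1O | target |

**Total step count:** 4
**Longest linear sequence:** 3 steps (1 → 3 → 6 → 9, or 4 → 5 → 6 → 9)

**Three steps most likely to fail**
1. **Step 4 (proposed new method).** The deactivated polyphenolic enone may give slow conversion, low ee, or racemisation through retro-Michael.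
   - Fallback (known chemistry): cyclise 6 racemically (NaOAc, EtOH, reflux), then isolate the (2S) enantiomer by preparative chiral-phase HPLC on an amylose column.
2. **Step 1.** Diprenylation may be unselective, giving mono-prenyl, O-prenyl or dearomatised products in low yield.
   - Fallback: bis-O-allylation of 1 (allyl bromide, K2CO3), double aromatic Claisen rearrangement (neat, about 200 °C) to the 3,5-diallyl compound, then cross-metathesis with 2-methyl-2-butene (Grubbs II) to give 3.
3. **Step 3.** Condensation of two electron-rich, phenolate-forming partners may stall or give partial racemic flavanone.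
   - Fallback: protect the 4-OH of 3 and the OH of 5 as MOM ethers (MOMCl, iPr2NEt). Run the Claisen–Schmidt with Ba(OH)2/MeOH, then remove the MOM groups with ZnBr2/n-PrSH in CH2Cl2.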